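**Retrosynthetic overview**
1. The target is the head-to-tail hydro-dimer of 7-methoxy-2,2-dimethyl-6-vinyl-2H-chromene. The bond between the stereocenter and the alkene carbon is cut to vinylarene 8 and E-alkenyl boronate 9, joined last by an enantioselective nickel hydride hydroalkenylation; both come from one aldehyde 7.
2. The pyran ring of 7 is cut at C4–C4a and C2–C3 into acetylene and a tertiary α-aryloxy radical released from redox-active ester 5 of a fibrate-type acid. This decarboxylative radical [4+2] annulation supplies both chromene units: unit A on the alkene and unit B on the stereocenter.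
3. Enabling feature: in each chromene, O1 bears the quaternary C2(CH3)2 (a stabilized tertiary α-aryloxy radical once a carboxyl placeholder leaves as CO2), C3=C4 is unsubstituted (acetylene as such), and C4a is an aromatic CH ortho to O1 and para to the C7 methoxy group.
4. Ring order: the benzene ring is bought in 1; the pyran ring is formed once (step 4) and carried into both halves; no ring is formed afterwards.

Key step: step 4

Assumption: the stereocenter of the given structure is S (CIP order aryl > alkenyl > methyl > H); the ligand enantiomer of step 7 is chosen for this configuration.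

**Route**

Step 1
Reactants: 1 4-hydroxy-2-methoxybenzaldehyde; 2 ethyl 2-bromo-2-methylpropanoate
Product: 3 ethyl 2-(4-formyl-3-methoxyphenoxy)-2-methylpropanoate
Conditions: 2 (2 equiv), K2CO3 (2 equiv), DMF, 80 °C
Reagents that add atoms: none
Why: Williamson-type etherification of the acidic para-formyl phenoxide with the tertiary α-bromo ester, the standard entry to α-aryloxyisobutyrates, with an aldehyde that has no α-hydrogen and is inert to carbonate.

Step 2
Reactants: 3 ethyl 2-(4-formyl-3-methoxyphenoxy)-2-methylpropanoate
Product: 4 2-(4-formyl-3-methoxyphenoxy)-2-methylpropanoic acid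
Conditions: LiOH·H2O (3 equiv), THF/H2O 3:1, 25 °C; then 1 M HCl
Reagents that add atoms: lithium hydroxide, [Li+].[OH-]
Why: Ester saponification, in which hydroxide cleaves the ester at room temperature while the non-enolizable aryl aldehyde survives dilute base.

Step 3
Reactants: 4 2-(4-formyl-3-methoxyphenoxy)-2-methylpropanoic acid
Product: 5 1,3-dioxoisoindolin-2-yl 2-(4-formyl-3-methoxyphenoxy)-2-methylpropanoate
Conditions: N-hydroxyphthalimide (1.1 equiv), N,N'-diisopropylcarbodiimide (1.1 equiv), DMAP (10 mol %), CH2Cl2, 0 → 25 °C
Reagents that add atoms: N-hydroxyphthalimide, ON1C(=O)c2ccccc2C1=O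
Why: Carbodiimide (Steglich-type) esterification gives the redox-active N-acyloxyphthalimide, a routine operation also for tertiary acids.

Step 4
Reactants: 5 1,3-dioxoisoindolin-2-yl 2-(4-formyl-3-methoxyphenoxy)-2-methylpropanoate; 6 acetylene
Product: 7 7-methoxy-2,2-dimethyl-2H-chromene-6-carbaldehyde
Conditions: fac-Ir(ppy)3 (1 mol %), acetylene (1 atm, solution saturated beforehand), DMF (0.05 M), blue LEDs (450 nm), 25 °C
Reagents that add atoms: none
Why: Proposed new method: photoexcited fac-Ir(ppy)3 reduces the N-acyloxyphthalimide, and loss of phthalimide anion and CO2 leaves the tertiary α-aryloxy radical on the future C2, which adds to acetylene (bond C2–C3); the σ-vinyl radical on C4 then attacks the aromatic CH para to the methoxy group (bond C4–C4a), and the cyclohexadienyl radical is oxidized by the tetravalent iridium and deprotonated by phthalimide anion, so the cycle is redox-neutral. The closest known reaction types are photoredox decarboxylative additions of redox-active esters to alkynes that end in homolytic aromatic substitution, the radical [4+2] annulation of N-aryl α-amino radicals with unsaturated partners to tetrahydroquinolines, and the use of acetylene gas as a two-carbon link between a carbon radical and an arene. The pyran ring closes by a 6-endo-trig attack of the vinyl radical on the arene (ortho closure), the 5-exo ipso attack being reversible and unproductive. No stereocenter is formed. The step needs, first, capture of the tertiary radical by acetylene before it is oxidized to the oxocarbenium ion, which a saturated acetylene solution and a low catalyst loading should secure. It needs, second, closure at the CH para to the methoxy group and not at the CH between the two oxygens, which is favoured because the formyl group turns the methyl of the methoxy group toward that second site and shields it.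

Step 5
Reactants: 7 7-methoxy-2,2-dimethyl-2H-chromene-6-carbaldehyde
Product: 8 7-methoxy-2,2-dimethyl-6-vinyl-2H-chromene
Conditions: Ph3PCH3Br (1.3 equiv), KOtBu (1.25 equiv), THF, 0 → 25 °C
Reagents that add atoms: methyltriphenylphosphonium bromide, C[P+](c1ccccc1)(c1ccccc1)c1ccccc1.[Br-]
Why: Wittig methylenation of the aryl aldehyde under basic conditions, which leave the chromene untouched and avoid any acid that would oligomerize the electron-rich styrene.

Step 6
Reactants: 7 7-methoxy-2,2-dimethyl-2H-chromene-6-carbaldehyde
Product: 9 2-[(E)-2-(7-methoxy-2,2-dimethyl-2H-chromen-6-yl)ethenyl]-4,4,5,5-tetramethyl-1,3,2-dioxaborolane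
Conditions: CH2(Bpin)2 (1.2 equiv), lithium 2,2,6,6-tetramethylpiperidide (LiTMP, 1.2 equiv), THF, 0 °C; then 7, −78 → 25 °C; then H2O
Reagents that add atoms: bis(pinacolatoboryl)methane, CC1(C)OB(CB2OC(C)(C)C(C)(C)O2)OC1(C)C
Why: Boron-Wittig olefination, in which the lithiated geminal diboronate adds to the aldehyde and syn-elimination of the boron–oxygen unit should give the trans alkenyl boronate selectively.

Step 7
Reactants: 8 7-methoxy-2,2-dimethyl-6-vinyl-2H-chromene; 9 2-[(E)-2-(7-methoxy-2,2-dimethyl-2H-chromen-6-yl)ethenyl]-4,4,5,5-tetramethyl-1,3,2-dioxaborolane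
Product: 10 6-[(1E,3S)-3-(7-methoxy-2,2-dimethyl-2H-chromen-6-yl)but-1-en-1-yl]-7-methoxy-2,2-dimethyl-2H-chromene
Conditions: Ni(cod)2 (10 mol %), chiral bis(oxazoline) ligand of the 4-benzyl BOX type (12 mol %, the enantiomer that leads to S), 9 (1.5 equiv), MeOH (5 equiv), THF, 25 °C
Reagents that add atoms: none
Why: Enantioselective nickel-catalysed hydroalkenylation of a vinylarene with an alkenylboron reagent, in which zerovalent nickel and methanol generate a nickel hydride that adds Markovnikov to the terminal vinyl group of 8 only (the cyclic chromene alkenes next to the quaternary C2 are too hindered), the chiral ligand fixes the face of the benzylic nickel centre and so sets the S stereocenter, and transmetalation and reductive elimination transfer the alkenyl group with retention of its E geometry.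

**Compound list**
1 | 4-hydroxy-2-methoxybenzaldehyde | COc1cc(O)ccc1C=O | starting material
2 | ethyl 2-bromo-2-methylpropanoate | CCOC(=O)C(C)(C)Br | starting material
3 | ethyl 2-(4-formyl-3-methoxyphenoxy)-2-methylpropanoate | CCOC(=O)C(C)(C)Oc1ccc(C=O)c(OC)c1 | intermediate
4 | 2-(4-formyl-3-methoxyphenoxy)-2-methylpropanoic acid | OC(=O)C(C)(C)Oc1ccc(C=O)c(OC)c1 | intermediate
5 | 1,3-dioxoisoindolin-2-yl 2-(4-formyl-3-methoxyphenoxy)-2-methylpropanoate | O=C(ON1C(=O)c2ccccc2C1=O)C(C)(C)Oc1ccc(C=O)c(OC)c1 | intermediate
6 | acetylene | C#C | starting material
7 | 7-methoxy-2,2-dimethyl-2H-chromene-6-carbaldehyde | COc1cc2c(cc1C=O)C=CC(C)(C)O2 | intermediate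
8 | 7-methoxy-2,2-dimethyl-6-vinyl-2H-chromene | COc1cc2c(cc1C=C)C=CC(C)(C)O2 | intermediate
9 | 2-[(E)-2-(7-methoxy-2,2-dimethyl-2H-chromen-6-yl)ethenyl]-4,4,5,5-tetramethyl-1,3,2-dioxaborolane | COc1cc2c(cc1/C=C/B3OC(C)(C)C(C)(C)O3)C=CC(C)(C)O2 | intermediate
10 | 6-[(1E,3S)-3-(7-methoxy-2,2-dimethyl-2H-chromen-6-yl)but-1-en-1-yl]-7-methoxy-2,2-dimethyl-2H-chromene | COc1cc2c(cc1/C=C/[C@H](C)c1cc3c(cc1OC)OC(C)(C)C=C3)C=CC(C)(C)O2 | target

**Step count and risks**
Total steps: 7. Longest linear sequence: 6 (steps 1, 2, 3, 4, then 5 or 6, then 7).

Steps most likely to fail: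

Step 4. The tertiary α-aryloxy radical may be oxidized to the oxocarbenium ion, or desaturated to the aryl isopropenyl ether, faster than it adds to acetylene. The ring closure may also partition between the two ortho CH sites. The fallback uses known chemistry, sets out from 1 and returns at 7. O-Alkylation of 1 with 3-chloro-3-methylbut-1-yne (K2CO3, KI, CuI cat., acetone, reflux) should give 2-methoxy-4-[(2-methylbut-3-yn-2-yl)oxy]benzaldehyde F1. Heating F1 in N,N-diethylaniline at about 190 °C should give 7 by the aryl propargyl ether Claisen rearrangement, 1,5-hydrogen shift and oxa-6π electrocyclization.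

Step 7. Enantioface discrimination at the benzylic nickel stage may be insufficient, 8 may undergo homo-hydrovinylation, or a chromene alkene may be hydrometalated. The fallback sets out from 8 and returns at 10. Asymmetric hydrovinylation of 8 with ethylene ([(allyl)NiBr]2, chiral phosphoramidite, NaB[3,5-(CF3)2C6H3]4, CH2Cl2, −70 °C) should give (S)-6-(but-3-en-2-yl)-7-methoxy-2,2-dimethyl-2H-chromene F2. E-Selective cross-metathesis of F2 with a second portion of 8 (second-generation Hoveyda–Grubbs catalyst, CH2Cl2, 40 °C) should then give 10.

Step 6. The elimination may be incompletely E-selective, or the electron-rich alkenyl boronate may protodeboronate during isolation. The fallback sets out from 8 and returns at 9 without any new compound. Cross-metathesis of 8 with vinylboronic acid pinacol ester (second-generation Grubbs catalyst, CH2Cl2, 40 °C) should deliver the E-alkenyl boronate 9 directly.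

**Further compounds**
F1 | step 4 | 2-methoxy-4-[(2-methylbut-3-yn-2-yl)oxy]benzaldehyde | COc1cc(OC(C)(C)C#C)ccc1C=O
F2 | step 7 | (S)-6-(but-3-en-2-yl)-7-methoxy-2,2-dimethyl-2H-chromene | C=C[C@H](C)c1cc2c(cc1OC)OC(C)(C)C=C2
F0 | step 6 | none | none
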